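(The earlier runs and the new flask stem from a simulated flask with constants of no real substance.)

Reagent is what starting material and first product compete for in the midnight flask, so follow one reagent molecule to its fork. If each step goes with the product of its two concentrations, reagent cancels from their ratio, and bis adduct gained per starting material lost is a selectivity factor times first product over starting material.

| setting | midnight | noon | flask |
|---|---|---|---|
| starting material | 0.038 M | 0.038 M | 0.038 M |
| reagent | 1.2 equiv | 0.60 equiv | 1.20 equiv |
| remark | the very flask that is asked about, followed so far | run made earlier |  |
| time |  |  | 40 min |

- midnight (time / min: bis adduct / %, starting material / %): 2.00: 20.4, 56.6; 6.00: 20.5, 57.3; 12.0: 19.4, 56.9; 15.0: 19.5, 57.0; 25.0: 19.8, 56.5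
- noon (time / s: bis adduct / %, starting material / %): 10.0: 2.5, 85.8; 25.0: 6.3, 78.4; 40.0: 7.8, 74.0; 60.0: 8.7, 71.2; 90.0: 10.2, 69.8

(standard deviation of a reading: 0.5 percentage points)

- removed bis adduct is counted in
- the earlier runs were read with a standard deviation of 0.5 percentage points
- steps thought possible: starting material + reagent -> first product + by-product; reagent + first product -> bis adduct + by-product; reagent + bis adduct -> triple product + by-product; reagent -> decomposition product; 2 reagent -> self-condensation product
- additions bring no volume worth counting

- gamma: at 40 min take out 90% of the bis adduct then present, then wait 80 min
- eta: at 40 min add reagent, 100% of the amount charged, then wait 80 min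
- delta: at 40 min add starting material, 50.0% of the amount charged, then wait 80 min
- theta: change nothing and wait 80 min more

* bis adduct, in percent of the starting material first charged, at 40 min
* what to do for the largest gain in bis adduct; "none" if nothing gains more than 2 percentage points (gamma / eta / delta / theta / none)
* bis adduct present, with what was taken out counted in, in percent of the starting material first charged, after gamma
* bis adduct present, with what was taken out counted in, in percent of the starting material first charged, after delta

In the noon run, from 10.0 s to 90.0 s, bis adduct rises by 7.7 percentage points while starting material falls by 16 points, a slope of 0.481. Taking first product as the unread remainder, its ratio to starting material goes from 0.136 to 0.287. So the readiness ratio, how many times readier first product is for reagent than starting material, reads 2.28.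

Integrated, the rule says first product is the fraction of starting material left, less that fraction raised to the ratio, divided by the ratio less one. You now have two ways to the midnight bis adduct. The mean of its readings is 19.9%. The noon ratio, applied to the mean midnight starting material of 56.9%, leaves a remainder of 20.3%. The gap is 0.40 points against a reading scatter of 0.5 points, and the remainder also counts triple product, so I commit to the mean. The midnight starting material reads 56.6% at 2.00 min and 56.5% at 25.0 min, so I take it that no working reagent stands there: I expect the gain from eta, and no change after gamma or delta.

The forecast gave 19.9%, eta, 19.9% after gamma and 19.9% after delta, on the ground “The reagent is therefore dead”. The flask gives 19.9%, with eta best at a gain of 24 points, and 19.9% after gamma and 19.9% after delta.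

    starting material + reagent → first product + by-product (k = 0.880 /M/s)
    reagent + first product → bis adduct + by-product (k = 2.20 /M/s)
    reagent + bis adduct → triple product + by-product (k = 0.320 /M/s)
    reagent → decomposition product (k = 3.50 × 10⁻⁵ /s)
    2 reagent → self-condensation product (k = 0.830 /M/s)

At the start of this flask, the first step uses reagent at 0.44 of the rate of the loss to self-condensation product, less than that loss. At 40.0 min the limiting reagent stands at 0% and starting material at 56.8%, where the readiness ratio gives 22.9% first product and the flask holds 21.7%. In the neighbour charged with 0.480 equiv, starting material stands at 73.6%, so the ratio gives 18.7% first product and a remainder of 7.74%. That neighbour holds 18.1% first product and 8.01% bis adduct.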